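**Strategy.** The flavanone is cut at C2–C3. Once O1 of ring A is etherified with the ring-B benzyl unit, the future C2 is an O1–CH2–aryl carbon whose hydrogens are activated by the ether oxygen and by the electron-rich ring B, and it is the sixth atom counted from C3. Decomposing a ring-A diazomethyl ketone with a chiral dirhodium tetracarboxylate places a metal carbene on C3; it takes one of the two enantiotopic hydrogens, so a single neutral operation makes the C2–C3 bond, completes ring C and fixes the (2S) centre. The precursor is a pentasubstituted ring-A diazoketone with the O1 vanillyl ether, a C5 silyl ether, the C6 2-methylbut-3-en-2-yl group and a C7 MOM ether.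

Key step: step 8

The tert-leucinate catalyst Rh2(PTTL)4 (dirhodium tetrakis[N-phthaloyl-tert-leucinate]) is taken as whichever antipode delivers the (2S) product.

Precursor design: both ring-A ethers are in place before the sigmatropic shift, so each oxygen is defined by construction and no selective alkylation of a diol is needed. The ring-B unit is attached as its alcohol, which avoids a labile 4-alkoxybenzyl halide. C5–O carries TBS (no C–H next to oxygen); the MOM groups at C7–O and C4'–O are beyond the reach of the carbene and inert to every base used.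

**Route**

Step 1
Reactants: 1 2,4,6-trihydroxyacetophenone
Product: 2 1-[2,6-dihydroxy-4-(methoxymethoxy)phenyl]ethan-1-one
Conditions: MOMCl (1.0 equiv), iPr2NEt, THF, 0 °C
Reagents that add atoms: chloromethyl methyl ether (MOMCl), COCCl
Why: MOM protection by O-alkylation of a phenol with an α-chloro ether: the 4-OH is the most acidic hydroxyl and the only one not held in a hydrogen bond to the acetyl oxygen, so one equivalent of MOMCl should react there first.

Step 2
Reactants: 2 1-[2,6-dihydroxy-4-(methoxymethoxy)phenyl]ethan-1-one; 3 prenyl bromide (1-bromo-3-methylbut-2-ene)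
Product: 4 1-[2-hydroxy-4-(methoxymethoxy)-6-(3-methylbut-2-en-1-yloxy)phenyl]ethan-1-one
Conditions: K2CO3, acetone, reflux
Reagents that add atoms: none
Why: Williamson ether synthesis: the two chelated hydroxyls of 2 are equivalent, and after the first SN2 alkylation by the allylic bromide the remaining hydroxyl stays locked to the carbonyl oxygen, which should hold the reaction at the mono-ether.

Step 3
Reactants: 5 vanillyl alcohol (4-(hydroxymethyl)-2-methoxyphenol)
Product: 6 [3-methoxy-4-(methoxymethoxy)phenyl]methanol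
Conditions: MOMCl (1.05 equiv), K2CO3, acetone, 0 °C → rt
Reagents that add atoms: chloromethyl methyl ether (MOMCl), COCCl
Why: MOM protection by Williamson-type O-alkylation: K2CO3 deprotonates only the phenol, so the phenoxide and not the benzylic alcohol should be alkylated.

Step 4
Reactants: 4 1-[2-hydroxy-4-(methoxymethoxy)-6-(3-methylbut-2-en-1-yloxy)phenyl]ethan-1-one; 6 [3-methoxy-4-(methoxymethoxy)phenyl]methanol
Product: 7 1-[2-{[3-methoxy-4-(methoxymethoxy)phenyl]methoxy}-4-(methoxymethoxy)-6-(3-methylbut-2-en-1-yloxy)phenyl]ethan-1-one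
Conditions: PPh3, DIAD, THF, 0 °C → rt
Reagents that add atoms: none
Why: Mitsunobu etherification: the single free, acidic phenol of 4 is the pronucleophile and displaces the phosphonium-activated primary benzylic oxygen of 6, so the future O1 ether is made without a choice between two phenols.

Step 5
Reactants: 7 1-[2-{[3-methoxy-4-(methoxymethoxy)phenyl]methoxy}-4-(methoxymethoxy)-6-(3-methylbut-2-en-1-yloxy)phenyl]ethan-1-one
Product: 8 1-[2-hydroxy-6-{[3-methoxy-4-(methoxymethoxy)phenyl]methoxy}-4-(methoxymethoxy)-3-(2-methylbut-3-en-2-yl)phenyl]ethan-1-one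
Conditions: Eu(fod)3 (10 mol %), CHCl3, 55 °C
Reagents that add atoms: none
Why: Aromatic Claisen rearrangement ([3,3]-sigmatropic shift) accelerated by chelation of europium between the acetyl oxygen and the allyl ether oxygen: the allyl unit is delivered with allylic inversion to the only free ortho carbon, and the dienone should tautomerise to the hydrogen-bonded phenol at a temperature low enough to hold back a further Cope shift to the para carbon.

Step 6
Reactants: 8 1-[2-hydroxy-6-{[3-methoxy-4-(methoxymethoxy)phenyl]methoxy}-4-(methoxymethoxy)-3-(2-methylbut-3-en-2-yl)phenyl]ethan-1-one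
Product: 9 1-[2-{[tert-butyl(dimethyl)silyl]oxy}-6-{[3-methoxy-4-(methoxymethoxy)phenyl]methoxy}-4-(methoxymethoxy)-3-(2-methylbut-3-en-2-yl)phenyl]ethan-1-one
Conditions: NaH (1.05 equiv), THF/DMF, 0 °C; TBSCl, rt
Reagents that add atoms: tert-butyldimethylsilyl chloride (TBSCl), CC(C)(C)[Si](C)(C)Cl
Why: O-silylation of a phenoxide: the phenol is far more acidic than the methyl ketone, so one equivalent of NaH should give only the phenoxide, which attacks TBSCl at oxygen despite its two ortho groups, while MOM ethers and alkenes are inert to these reagents.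

Step 7
Reactants: 9 1-[2-{[tert-butyl(dimethyl)silyl]oxy}-6-{[3-methoxy-4-(methoxymethoxy)phenyl]methoxy}-4-(methoxymethoxy)-3-(2-methylbut-3-en-2-yl)phenyl]ethan-1-one
Product: 11 2-diazo-1-[2-{[tert-butyl(dimethyl)silyl]oxy}-6-{[3-methoxy-4-(methoxymethoxy)phenyl]methoxy}-4-(methoxymethoxy)-3-(2-methylbut-3-en-2-yl)phenyl]ethan-1-one, via trifluoroacetyl ketone 10 (not isolated)
Conditions: LiN(SiMe3)2, THF, −78 °C, then CF3CO2CH2CF3; cold 5% aq. HCl work-up; MsN3, Et3N, H2O (1 equiv), MeCN, rt
Reagents that add atoms: 2,2,2-trifluoroethyl trifluoroacetate, O=C(OCC(F)(F)F)C(F)(F)F (its CF3CO group stays only in 10); methanesulfonyl azide, CS(=O)(=O)N=[N+]=[N-]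
Why: Detrifluoroacetylative (Regitz-type) diazo transfer: the kinetic lithium enolate of the methyl ketone is C-acylated by the trifluoroacetate, and the activated 1,3-diketone 10 takes the diazo group from MsN3 with loss of the trifluoroacetyl group to the sulfonamide, the enolate being kept at −78 °C so that the neighbouring silyl group should not migrate.

Step 8
Reactants: 11 2-diazo-1-[2-{[tert-butyl(dimethyl)silyl]oxy}-6-{[3-methoxy-4-(methoxymethoxy)phenyl]methoxy}-4-(methoxymethoxy)-3-(2-methylbut-3-en-2-yl)phenyl]ethan-1-one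
Product: 12 (2S)-5-{[tert-butyl(dimethyl)silyl]oxy}-2-[3-methoxy-4-(methoxymethoxy)phenyl]-7-(methoxymethoxy)-6-(2-methylbut-3-en-2-yl)-2,3-dihydro-4H-chromen-4-one
Conditions: Rh2(PTTL)4 (2 mol %, enantiomer giving the (2S) product), CH2Cl2, 0 °C, slow addition of 11 (final concentration about 0.01 M)
Reagents that add atoms: none
Why: Rh2(PTTL)4 expels N2 from 11 to give an electrophilic rhodium carbenoid at C3, which takes up one of the two enantiotopic hydrogens of the O1–CH2–aryl group in a concerted, asynchronous three-centre insertion that forms the C2–C3 bond with retention at C2. The closest known reaction type is the enantioselective dirhodium-catalysed intramolecular C–H insertion of ortho-alkoxyaryl diazoketones to 2-substituted chroman-4-ones. Ring C closes as a six-membered ring by 1,6-insertion, the chain C3–C4–C4a–C8a–O1–C2 folding so that the carbenoid carbon reaches the C2–H bond. The new C2 centre is controlled by the catalyst alone: the four N-phthaloyl-tert-leucinate ligands form a chiral pocket around the carbenoid that tells the two hydrogens apart, the substrate having no other stereocentre. The step needs chemoselectivity for this C–H bond over oxonium ylide formation at O1 followed by benzyl shift, over addition to ring B and over carbene dimerisation, and it needs enantioselectivity. The substrate favours the insertion through a C–H bond activated by O1 and by the 4'-oxygenated ring B, an O1 lone pair delocalised into the acyl-bearing ring A, a C5 oxygen that bears silicon in place of a C–H carbon and is shielded by its neighbours, and a vinyl group held meta to the acyl carbon and out of reach, while slow addition at low concentration limits dimerisation.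

Step 9
Reactants: 12 (2S)-5-{[tert-butyl(dimethyl)silyl]oxy}-2-[3-methoxy-4-(methoxymethoxy)phenyl]-7-(methoxymethoxy)-6-(2-methylbut-3-en-2-yl)-2,3-dihydro-4H-chromen-4-one
Product: 13 (2S)-5-hydroxy-2-[3-methoxy-4-(methoxymethoxy)phenyl]-7-(methoxymethoxy)-6-(2-methylbut-3-en-2-yl)-2,3-dihydro-4H-chromen-4-one
Conditions: TBAF, AcOH (1:1), THF, 0 °C
Reagents that add atoms: none
Why: Fluoride-induced desilylation of an aryl silyl ether, driven by the strong Si–F bond: acetic acid buffers the phenoxide so that the flavanone should not open by retro-oxa-Michael reaction and C2 keeps its configuration.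

Step 10
Reactants: 13 (2S)-5-hydroxy-2-[3-methoxy-4-(methoxymethoxy)phenyl]-7-(methoxymethoxy)-6-(2-methylbut-3-en-2-yl)-2,3-dihydro-4H-chromen-4-one
Product: 14 (2S)-5,7-dihydroxy-2-(4-hydroxy-3-methoxyphenyl)-6-(2-methylbut-3-en-2-yl)-2,3-dihydro-4H-chromen-4-one (target)
Conditions: HCl (about 1 M) in MeOH, 35 °C
Reagents that add atoms: none
Why: Acid-catalysed transacetalisation of both aryl MOM ethers to methanol: under dilute acid at mild temperature the monosubstituted alkene and the C2–O1 bond should stay untouched, so the (2S) centre is retained.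

**Compound list**

1 | 2,4,6-trihydroxyacetophenone | CC(=O)c1c(O)cc(O)cc1O | starting material
2 | 1-[2,6-dihydroxy-4-(methoxymethoxy)phenyl]ethan-1-one | CC(=O)c1c(O)cc(OCOC)cc1O | intermediate
3 | prenyl bromide (1-bromo-3-methylbut-2-ene) | CC(C)=CCBr | starting material
4 | 1-[2-hydroxy-4-(methoxymethoxy)-6-(3-methylbut-2-en-1-yloxy)phenyl]ethan-1-one | CC(=O)c1c(O)cc(OCOC)cc1OCC=C(C)C | intermediate
5 | vanillyl alcohol (4-(hydroxymethyl)-2-methoxyphenol) | COc1cc(CO)ccc1O | starting material
6 | [3-methoxy-4-(methoxymethoxy)phenyl]methanol | COCOc1ccc(CO)cc1OC | intermediate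
7 | 1-[2-{[3-methoxy-4-(methoxymethoxy)phenyl]methoxy}-4-(methoxymethoxy)-6-(3-methylbut-2-en-1-yloxy)phenyl]ethan-1-one | CC(=O)c1c(OCC=C(C)C)cc(OCOC)cc1OCc1ccc(OCOC)c(OC)c1 | intermediate
8 | 1-[2-hydroxy-6-{[3-methoxy-4-(methoxymethoxy)phenyl]methoxy}-4-(methoxymethoxy)-3-(2-methylbut-3-en-2-yl)phenyl]ethan-1-one | CC(=O)c1c(O)c(C(C)(C)C=C)c(OCOC)cc1OCc1ccc(OCOC)c(OC)c1 | intermediate
9 | 1-[2-{[tert-butyl(dimethyl)silyl]oxy}-6-{[3-methoxy-4-(methoxymethoxy)phenyl]methoxy}-4-(methoxymethoxy)-3-(2-methylbut-3-en-2-yl)phenyl]ethan-1-one | CC(=O)c1c(O[Si](C)(C)C(C)(C)C)c(C(C)(C)C=C)c(OCOC)cc1OCc1ccc(OCOC)c(OC)c1 | intermediate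
10 | 1-[2-{[tert-butyl(dimethyl)silyl]oxy}-6-{[3-methoxy-4-(methoxymethoxy)phenyl]methoxy}-4-(methoxymethoxy)-3-(2-methylbut-3-en-2-yl)phenyl]-4,4,4-trifluorobutane-1,3-dione (not isolated) | O=C(CC(=O)C(F)(F)F)c1c(O[Si](C)(C)C(C)(C)C)c(C(C)(C)C=C)c(OCOC)cc1OCc1ccc(OCOC)c(OC)c1 | intermediate
11 | 2-diazo-1-[2-{[tert-butyl(dimethyl)silyl]oxy}-6-{[3-methoxy-4-(methoxymethoxy)phenyl]methoxy}-4-(methoxymethoxy)-3-(2-methylbut-3-en-2-yl)phenyl]ethan-1-one | C=CC(C)(C)c1c(OCOC)cc(OCc2ccc(OCOC)c(OC)c2)c(C(=O)C=[N+]=[N-])c1O[Si](C)(C)C(C)(C)C | intermediate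
12 | (2S)-5-{[tert-butyl(dimethyl)silyl]oxy}-2-[3-methoxy-4-(methoxymethoxy)phenyl]-7-(methoxymethoxy)-6-(2-methylbut-3-en-2-yl)-2,3-dihydro-4H-chromen-4-one | C=CC(C)(C)c1c(OCOC)cc2c(c1O[Si](C)(C)C(C)(C)C)C(=O)C[C@@H](c1ccc(OCOC)c(OC)c1)O2 | intermediate
13 | (2S)-5-hydroxy-2-[3-methoxy-4-(methoxymethoxy)phenyl]-7-(methoxymethoxy)-6-(2-methylbut-3-en-2-yl)-2,3-dihydro-4H-chromen-4-one | C=CC(C)(C)c1c(OCOC)cc2c(c1O)C(=O)C[C@@H](c1ccc(OCOC)c(OC)c1)O2 | intermediate
14 | (2S)-5,7-dihydroxy-2-(4-hydroxy-3-methoxyphenyl)-6-(2-methylbut-3-en-2-yl)-2,3-dihydro-4H-chromen-4-one | C=CC(C)(C)c1c(O)cc2c(c1O)C(=O)C[C@@H](c1ccc(O)c(OC)c1)O2 | target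

**Totals**

Total step count: 10.
Longest linear sequence: 9 steps (steps 1, 2, 4, 5, 6, 7, 8, 9, 10 from compound 1); step 3 is the side branch.

**Steps most likely to fail**

1. Step 8 (key step). The carbenoid may be captured by the O1 lone pair (oxonium ylide, then shift of the benzyl group), may add to ring B, or the hydrogen transfer may become stepwise so that the two enantiotopic hydrogens are poorly distinguished. The fallback forms the C2–aryl bond instead; it sets out from 4 and comes back at 12. Condensation of 4 with N,N-dimethylformamide dimethyl acetal (toluene, 90 °C) should give the enaminone (E)-3-(dimethylamino)-1-[2-hydroxy-4-(methoxymethoxy)-6-(3-methylbut-2-en-1-yloxy)phenyl]prop-2-en-1-one F1. Brief treatment with dilute acid should close it, with loss of dimethylamine, to 7-(methoxymethoxy)-5-(3-methylbut-2-en-1-yloxy)-4H-chromen-4-one F2. The Eu(fod)3-catalysed Claisen rearrangement of this chelating 5-O-prenyl ether should give 5-hydroxy-7-(methoxymethoxy)-6-(2-methylbut-3-en-2-yl)-4H-chromen-4-one F3, which is silylated (NaH, TBSCl) to 5-{[tert-butyl(dimethyl)silyl]oxy}-7-(methoxymethoxy)-6-(2-methylbut-3-en-2-yl)-4H-chromen-4-one F4. Commercial 4-bromo-2-methoxyphenol is protected (MOMCl, K2CO3) as 4-bromo-2-methoxy-1-(methoxymethoxy)benzene F5. Bromine–lithium exchange (n-BuLi, −78 °C), B(OiPr)3 and mild hydrolysis convert it into [3-methoxy-4-(methoxymethoxy)phenyl]boronic acid F6. Rhodium-catalysed enantioselective 1,4-addition (Hayashi–Miyaura reaction) of F6 to F4, with [Rh(OH)(cod)]2 and the antipode of a chiral bisphosphine that delivers the (2S) adduct, in toluene/water without added base, should give 12.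

2. Step 5. The sigmatropic shift may run on (Cope shift of the dienone to the para carbon) before tautomerisation, or the new phenol may add to the vinyl group. The fallback uses a substrate whose para carbon is blocked; it sets out from 1 and comes back at 8. Alkylation of 1 at its most acidic 4-OH with prenyl bromide 3 (K2CO3, acetone, rt) should give 1-[2,6-dihydroxy-4-(3-methylbut-2-en-1-yloxy)phenyl]ethan-1-one F7. In this symmetric ether both ortho carbons are equivalent and the para carbon carries the acetyl group, so the thermal Claisen rearrangement (N,N-diethylaniline, 190 °C) can end only at an ortho carbon and should give 1-[2,4,6-trihydroxy-3-(2-methylbut-3-en-2-yl)phenyl]ethan-1-one F8. MOMCl/iPr2NEt on the non-chelated 4-OH should give 1-[2,6-dihydroxy-4-(methoxymethoxy)-3-(2-methylbut-3-en-2-yl)phenyl]ethan-1-one F9. Mitsunobu etherification with 6 at the chelated hydroxyl that is not flanked by the tertiary alkyl group should then give 8.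

3. Step 10. While the MOM groups are solvolysed, acid may promote addition of the C5 or C7 hydroxyl to the vinyl group or ionisation of the C2–O1 bond with erosion of enantiopurity. The fallback avoids protic acid; it sets out from 12 and comes back at 14. Treatment of 12 with TMSOTf and 2,2'-bipyridyl (CH2Cl2, 0 °C) should exchange both aryl MOM ethers for trimethylsilyl ethers and give (2S)-5-{[tert-butyl(dimethyl)silyl]oxy}-2-[3-methoxy-4-(trimethylsilyloxy)phenyl]-6-(2-methylbut-3-en-2-yl)-7-(trimethylsilyloxy)-2,3-dihydro-4H-chromen-4-one F10. Buffered fluoride (TBAF, AcOH, THF, 0 °C) should then remove all three silyl groups in one operation and give 14.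

**Further compounds**

F1 | step 8 | (E)-3-(dimethylamino)-1-[2-hydroxy-4-(methoxymethoxy)-6-(3-methylbut-2-en-1-yloxy)phenyl]prop-2-en-1-one | CN(C)/C=C/C(=O)c1c(O)cc(OCOC)cc1OCC=C(C)C
F2 | step 8 | 7-(methoxymethoxy)-5-(3-methylbut-2-en-1-yloxy)-4H-chromen-4-one | O=c1ccoc2cc(OCOC)cc(OCC=C(C)C)c12
F3 | step 8 | 5-hydroxy-7-(methoxymethoxy)-6-(2-methylbut-3-en-2-yl)-4H-chromen-4-one | O=c1ccoc2cc(OCOC)c(C(C)(C)C=C)c(O)c12
F4 | step 8 | 5-{[tert-butyl(dimethyl)silyl]oxy}-7-(methoxymethoxy)-6-(2-methylbut-3-en-2-yl)-4H-chromen-4-one | O=c1ccoc2cc(OCOC)c(C(C)(C)C=C)c(O[Si](C)(C)C(C)(C)C)c12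
F5 | step 8 | 4-bromo-2-methoxy-1-(methoxymethoxy)benzene | COCOc1ccc(Br)cc1OC
F6 | step 8 | [3-methoxy-4-(methoxymethoxy)phenyl]boronic acid | COCOc1ccc(B(O)O)cc1OC
F7 | step 5 | 1-[2,6-dihydroxy-4-(3-methylbut-2-en-1-yloxy)phenyl]ethan-1-one | CC(=O)c1c(O)cc(OCC=C(C)C)cc1O
F8 | step 5 | 1-[2,4,6-trihydroxy-3-(2-methylbut-3-en-2-yl)phenyl]ethan-1-one | CC(=O)c1c(O)cc(O)c(C(C)(C)C=C)c1O
F9 | step 5 | 1-[2,6-dihydroxy-4-(methoxymethoxy)-3-(2-methylbut-3-en-2-yl)phenyl]ethan-1-one | CC(=O)c1c(O)cc(OCOC)c(C(C)(C)C=C)c1O
F10 | step 10 | (2S)-5-{[tert-butyl(dimethyl)silyl]oxy}-2-[3-methoxy-4-(trimethylsilyloxy)phenyl]-6-(2-methylbut-3-en-2-yl)-7-(trimethylsilyloxy)-2,3-dihydro-4H-chromen-4-one | C=CC(C)(C)c1c(O[Si](C)(C)C)cc2c(c1O[Si](C)(C)C(C)(C)C)C(=O)C[C@@H](c1ccc(O[Si](C)(C)C)c(OC)c1)O2
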